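**Retrosynthetic overview**

1. Target 37 comes from its tert-butyl ester 36, whose central ester C–O bond is made by carboxylate opening of spiro-epoxide 18 (eastern, lactone half) with acid 35 (western, acyl half); the epoxide already carries the tertiary-alcohol stereocenter.
2. The two halves are antipodal at their isopropyl- and side-chain-bearing ring carbons, so 18 and 35 derive from mirror-image seven-membered lactones 17 and 29, made by one sequence run with one or the other enantiomer of BINOL.
3. Lactones 17/29 arise by ring-closing metathesis of a 2-(acyloxymethyl)acrylate onto a vinyl group (alkene geometry fixed by the ring); the exocyclic methylene comes from a γ-lactone by selenolate opening and selenoxide elimination.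
4. The cyclohexane with its four contiguous cis stereocenters comes from a templated enantioselective Diels–Alder/lactonization of dienol 4 with dibenzyl maleate (new step); 4 comes from isobutyraldehyde.
5. Acid 35 comes from 29 by lactone hydrolysis and excision of the ring carboxyl (iodo-β-lactone, loss of CO2). Ring order: cyclohexene plus γ-lactone (one step), then the seven-membered lactone, then the oxirane (eastern) or a transient β-lactone (western).

Assumption: the stereodescriptors of the given SMILES are taken literally, which makes the two halves antipodal at the isopropyl/side-chain carbons; which BINOL enantiomer delivers the eastern series is to be established on the first run.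

**Route**

Step 1
Reactants: 1 isobutyraldehyde; 2 triethyl (E)-4-phosphonocrotonate
Product: 3 ethyl (2E,4E)-6-methylhepta-2,4-dienoate
Conditions: LiN(SiMe3)2, THF, −78 °C to 0 °C
Reagents that add atoms: none
Why: Vinylogous Horner–Wadsworth–Emmons olefination of an aliphatic aldehyde gives the (E,E)-dienoate.

Step 2
Reactants: 3 ethyl (2E,4E)-6-methylhepta-2,4-dienoate
Product: 4 (2E,4E)-6-methylhepta-2,4-dien-1-ol
Conditions: iBu2AlH (2.2 equiv), CH2Cl2, −78 °C; aq potassium sodium tartrate
Reagents that add atoms: none
Why: 1,2-Reduction of the conjugated ester by the aluminium hydride leaves the diene geometry intact.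

Step 3
Reactants: 4 (2E,4E)-6-methylhepta-2,4-dien-1-ol; 5 dibenzyl maleate
Product: 7 eastern lactone benzyl ester (benzyl all-cis-3-oxo-5-isopropyl-1,3,3a,4,5,7a-hexahydroisobenzofuran-4-carboxylate), via eastern cycloadduct diester 6 (not isolated)
Conditions: BINOL (20 mol %, whichever enantiomer delivers 7), ZnMe2 (1 equiv), MeMgBr (1 equiv), CH2Cl2, 0 °C to rt; aq NH4Cl
Reagents that add atoms: none
Why: Proposed new method: a (BINOLate)Zn/Mg bimetallic template holds the dienol as its magnesium alkoxide and one ester carbonyl of the maleate, so the cycloaddition runs intramolecularly inside a chiral pocket that selects one diene face; the endo transition state of the cis-diester places both carboxyls syn to the outward isopropyl and CH2O groups (four cis stereocenters), and the alkoxide then lactonizes onto the adjacent ester with loss of benzyl oxide, which tells the two carboxyls apart; closest known reaction type: the Lewis-acid-templated Diels–Alder of 2,4-dienols with methyl acrylate under BINOL/ZnMe2/MeMgBr and the thermal Diels–Alder/lactonization of dienols with maleic anhydride.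

Step 4
Reactants: 7 eastern lactone benzyl ester
Product: 8 eastern lactone acid (all-cis-3-oxo-5-isopropyloctahydroisobenzofuran-4-carboxylic acid)
Conditions: H2 (1 atm), 10% Pd/C, EtOAc, rt
Reagents that add atoms: none
Why: Heterogeneous hydrogenation saturates the ring alkene and hydrogenolyses the benzyl ester in one operation without touching a stereocenter.

Step 5
Reactants: 8 eastern lactone acid
Product: 9 eastern thioester (S-ethyl thioester of 8)
Conditions: EtSH, DCC, DMAP (cat.), CH2Cl2, 0 °C to rt
Reagents that add atoms: ethanethiol, CCS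
Why: Steglich-type thioesterification prepares the free carboxyl for a reduction that the lactone survives.

Step 6
Reactants: 9 eastern thioester
Product: 10 eastern aldehyde (all-cis-3-oxo-5-isopropyloctahydroisobenzofuran-4-carbaldehyde)
Conditions: Et3SiH, 10% Pd/C, acetone, rt
Reagents that add atoms: none
Why: Fukuyama reduction stops at the aldehyde under neutral conditions, so the lactone and the α-stereocenter are untouched.

Step 7
Reactants: 10 eastern aldehyde
Product: 11 eastern vinyl lactone (all-cis-7-ethenyl-6-isopropylhexahydroisobenzofuran-1(3H)-one)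
Conditions: Ph3PCH3Br, KN(SiMe3)2, THF, −78 °C to 0 °C
Reagents that add atoms: methyltriphenylphosphonium bromide, C[P+](c1ccccc1)(c1ccccc1)c1ccccc1.[Br-]
Why: Wittig methylenation with the non-stabilised ylide at low temperature outruns epimerisation of the α-branched aldehyde.

Step 8
Reactants: 11 eastern vinyl lactone
Product: 12 eastern seleno acid (all-cis-2-ethenyl-3-isopropyl-6-[(phenylselanyl)methyl]cyclohexane-1-carboxylic acid)
Conditions: (PhSe)2, NaBH4, DMF, 120 °C; aq HCl
Reagents that add atoms: diphenyl diselenide, c1ccc(cc1)[Se][Se]c1ccccc1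
Why: SN2 cleavage of the lactone alkyl–oxygen bond by the soft selenolate (Liotta-type lactone opening) frees the ring carboxyl and leaves all ring stereocenters untouched.

Step 9
Reactants: 12 eastern seleno acid
Product: 14 eastern dienoic acid (all-cis-2-ethenyl-3-isopropyl-6-methylidenecyclohexane-1-carboxylic acid), via eastern selenoxide 13 (not isolated)
Conditions: NaIO4, MeOH/H2O, 0 °C to rt; then 50 °C
Reagents that add atoms: none
Why: Selenoxide syn-elimination can only take the ring hydrogen next to the CH2Se carbon, so the exocyclic methylene forms regiospecifically.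

Step 10
Reactants: 14 eastern dienoic acid; 15 tert-butyl 2-(bromomethyl)acrylate
Product: 16 eastern triene ester (2-(tert-butoxycarbonyl)allyl ester of 14)
Conditions: Cs2CO3 (0.6 equiv), DMF, 0 °C to rt
Reagents that add atoms: none
Why: Carboxylate O-alkylation by the reactive allylic bromide (direct and allylic-shift attack give the same ester) needs only mild base, so the β,γ-unsaturated acid is not isomerised.

Step 11
Reactants: 16 eastern triene ester
Product: 17 eastern seven-membered lactone (tert-butyl 9-methylidene-1-oxo-6-isopropyl-1,3,5a,6,7,8,9,9a-octahydro-2-benzoxepine-4-carboxylate, cis ring fusion, isopropyl cis to C-5)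
Conditions: second-generation Hoveyda–Grubbs catalyst, RuCl2(H2IMes)(=CHC6H4-2-OiPr) (10 mol %), toluene (2 mM), 80 °C
Reagents that add atoms: none
Why: Ring-closing metathesis starts at the monosubstituted vinyl group and closes onto the acrylate; the cis ring fusion holds both arms together and the seven-membered ring enforces the needed alkene geometry (ring carbon cis to CH2O, trans to the ester).

Step 12
Reactants: 17 eastern seven-membered lactone
Product: 18 eastern spiro-epoxide (9-spiro-oxirane of 17, oxirane oxygen trans to C-1, oxirane CH2 cis to C-1)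
Conditions: mCPBA, Na2HPO4, CH2Cl2, 0 °C
Reagents that add atoms: mCPBA, OOC(=O)c1cccc(Cl)c1
Why: Prilezhaev epoxidation takes only the electron-richer 1,1-disubstituted alkene, and the axial side-chain carbon at the ring fusion shields the upper face, so oxygen adds from below and sets the spiro carbon.

Step 13
Reactants: 4 (2E,4E)-6-methylhepta-2,4-dien-1-ol; 5 dibenzyl maleate
Product: 20 western lactone benzyl ester (mirror image of 7), via western cycloadduct diester 19 (not isolated)
Conditions: BINOL (20 mol %, whichever enantiomer delivers 20), ZnMe2 (1 equiv), MeMgBr (1 equiv), CH2Cl2, 0 °C to rt; aq NH4Cl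
Reagents that add atoms: none
Why: Proposed new method: the same bimetallic BINOLate template Diels–Alder/lactonization as in step 3, where the antipodal ligand selects the other diene face while endo addition and lactonization onto the adjacent ester again give the all-cis lactone; closest known reaction type: the BINOL/ZnMe2/MeMgBr-templated Diels–Alder of 2,4-dienols with methyl acrylate.

Step 14
Reactants: 20 western lactone benzyl ester
Product: 21 western lactone acid (mirror image of 8)
Conditions: H2 (1 atm), 10% Pd/C, EtOAc, rt
Reagents that add atoms: none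
Why: Hydrogenation and benzyl ester hydrogenolysis as in step 4, with no stereocenter touched.

Step 15
Reactants: 21 western lactone acid
Product: 22 western thioester (mirror image of 9)
Conditions: EtSH, DCC, DMAP (cat.), CH2Cl2, 0 °C to rt
Reagents that add atoms: ethanethiol, CCS
Why: Steglich-type thioesterification as in step 5.

Step 16
Reactants: 22 western thioester
Product: 23 western aldehyde (mirror image of 10)
Conditions: Et3SiH, 10% Pd/C, acetone, rt
Reagents that add atoms: none
Why: Fukuyama reduction as in step 6 gives the aldehyde without epimerisation.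

Step 17
Reactants: 23 western aldehyde
Product: 24 western vinyl lactone (mirror image of 11)
Conditions: Ph3PCH3Br, KN(SiMe3)2, THF, −78 °C to 0 °C
Reagents that add atoms: methyltriphenylphosphonium bromide, C[P+](c1ccccc1)(c1ccccc1)c1ccccc1.[Br-]
Why: Wittig methylenation as in step 7.

Step 18
Reactants: 24 western vinyl lactone
Product: 25 western seleno acid (mirror image of 12)
Conditions: (PhSe)2, NaBH4, DMF, 120 °C; aq HCl
Reagents that add atoms: diphenyl diselenide, c1ccc(cc1)[Se][Se]c1ccccc1
Why: SN2 lactone opening by selenolate as in step 8.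

Step 19
Reactants: 25 western seleno acid
Product: 27 western dienoic acid (mirror image of 14), via western selenoxide 26 (not isolated)
Conditions: NaIO4, MeOH/H2O, 0 °C to rt; then 50 °C
Reagents that add atoms: none
Why: Regiospecific selenoxide syn-elimination as in step 9.

Step 20
Reactants: 27 western dienoic acid; 15 tert-butyl 2-(bromomethyl)acrylate
Product: 28 western triene ester (mirror image of 16)
Conditions: Cs2CO3 (0.6 equiv), DMF, 0 °C to rt
Reagents that add atoms: none
Why: Carboxylate O-alkylation as in step 10.

Step 21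
Reactants: 28 western triene ester
Product: 29 western seven-membered lactone (mirror image of 17)
Conditions: second-generation Hoveyda–Grubbs catalyst, RuCl2(H2IMes)(=CHC6H4-2-OiPr) (10 mol %), toluene (2 mM), 80 °C
Reagents that add atoms: none
Why: Ring-closing metathesis as in step 11; here the ring carboxyl serves as a temporary tether that fixes the side-chain alkene geometry.

Step 22
Reactants: 29 western seven-membered lactone
Product: 30 western hydroxy acid (all-cis-3-isopropyl-6-methylidene-2-[(E)-3-tert-butoxy-2-(hydroxymethyl)-3-oxoprop-1-enyl]cyclohexane-1-carboxylic acid)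
Conditions: LiOH, THF/H2O, 0 °C; 1 M HCl to pH 3
Reagents that add atoms: lithium hydroxide, [Li+].[OH-]
Why: Saponification of the seven-membered lactone is much faster than attack on the tert-butyl ester, so the ring carboxyl and the (E)-2-(hydroxymethyl)acrylate side chain are released with the ring-derived geometry.

Step 23
Reactants: 30 western hydroxy acid
Product: 31 western iodo-β-lactone (cis-fused β-lactone; lactone oxygen and CH2I on the former methylidene carbon)
Conditions: I2, NaHCO3, MeCN/H2O, 0 °C, dark
Reagents that add atoms: iodine, II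
Why: Kinetic iodolactonization of a β,γ-unsaturated acid closes the four-membered ring by Markovnikov attack of the carboxylate at the tertiary carbon.

Step 24
Reactants: 31 western iodo-β-lactone
Product: 33 western allylic acetate (tert-butyl (E)-3-[3-(acetoxymethyl)-6-isopropylcyclohex-2-en-1-yl]-2-(hydroxymethyl)acrylate, 1,6-cis), via western allylic iodide 32 (not isolated)
Conditions: DMF, 100 °C; then CsOAc, 40 °C
Reagents that add atoms: caesium acetate, [Cs+].[O-]C(C)=O
Why: Thermal cycloreversion of the β-lactone expels CO2 and leaves the trisubstituted ring alkene, after which acetate displaces the primary allylic iodide by SN2.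

Step 25
Reactants: 33 western allylic acetate
Product: 34 western acetoxy acid (free acrylic acid of 33)
Conditions: TFA/CH2Cl2 (1:4), 0 °C
Reagents that add atoms: none
Why: Acidolysis of the tert-butyl ester is done while the ring allylic oxygen is still an acid-stable acetate.

Step 26
Reactants: 34 western acetoxy acid
Product: 35 western acid ((E)-2-(hydroxymethyl)-3-[3-(hydroxymethyl)-6-isopropylcyclohex-2-en-1-yl]acrylic acid, 1,6-cis)
Conditions: K2CO3, MeOH, 0 °C; 1 M HCl to pH 3
Reagents that add atoms: none
Why: Zemplén-type methanolysis removes the unhindered acetate and leaves the conjugated carboxylate alone.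

Step 27
Reactants: 18 eastern spiro-epoxide; 35 western acid
Product: 36 tert-butyl ester of the target
Conditions: Cs2CO3 (20 mol %), DMF, 60 °C
Reagents that add atoms: none
Why: The caesium carboxylate opens the 2,2-disubstituted oxirane by SN2 at its CH2 terminus (carboxylic acid–epoxide addition), so the C–O bond at the quaternary carbon and the tertiary-alcohol configuration are retained, and the far less nucleophilic hydroxyls need no protection.

Step 28
Reactants: 36 tert-butyl ester of the target
Product: 37 CNP0361406.12
Conditions: TFA/CH2Cl2 (1:4), 0 °C; aq NaHCO3 wash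
Reagents that add atoms: none
Why: Acidolysis of the last tert-butyl ester is run cold and short so that the tertiary alcohol, the allylic alcohols and both ester links survive.

**Compound list**

1 | isobutyraldehyde | CC(C)C=O | starting material
2 | triethyl (E)-4-phosphonocrotonate | CCOC(=O)/C=C/CP(=O)(OCC)OCC | starting material
3 | ethyl (2E,4E)-6-methylhepta-2,4-dienoate | CCOC(=O)/C=C/C=C/C(C)C | intermediate
4 | (2E,4E)-6-methylhepta-2,4-dien-1-ol | OC/C=C/C=C/C(C)C | intermediate
5 | dibenzyl maleate | O=C(OCc1ccccc1)/C=C\C(=O)OCc1ccccc1 | starting material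
6 | eastern cycloadduct diester: dibenzyl 3-(hydroxymethyl)-6-isopropylcyclohex-4-ene-1,2-dicarboxylate, all four substituents cis | CC(C)[C@H]1C=C[C@@H](CO)[C@@H](C(=O)OCc2ccccc2)[C@H]1C(=O)OCc3ccccc3 | intermediate (not isolated)
7 | eastern lactone benzyl ester: benzyl 3-oxo-5-isopropyl-1,3,3a,4,5,7a-hexahydroisobenzofuran-4-carboxylate, all-cis | CC(C)[C@H]1C=C[C@H]2COC(=O)[C@H]2[C@H]1C(=O)OCc3ccccc3 | intermediate
8 | eastern lactone acid: 3-oxo-5-isopropyloctahydroisobenzofuran-4-carboxylic acid, all-cis | CC(C)[C@H]1CC[C@H]2COC(=O)[C@H]2[C@H]1C(=O)O | intermediate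
9 | eastern thioester: S-ethyl thioester of 8 | CC(C)[C@H]1CC[C@H]2COC(=O)[C@H]2[C@H]1C(=O)SCC | intermediate
10 | eastern aldehyde: 3-oxo-5-isopropyloctahydroisobenzofuran-4-carbaldehyde, all-cis | CC(C)[C@H]1CC[C@H]2COC(=O)[C@H]2[C@H]1C=O | intermediate
11 | eastern vinyl lactone: 7-ethenyl-6-isopropylhexahydroisobenzofuran-1(3H)-one, all-cis | CC(C)[C@H]1CC[C@H]2COC(=O)[C@H]2[C@H]1C=C | intermediate
12 | eastern seleno acid: 2-ethenyl-3-isopropyl-6-[(phenylselanyl)methyl]cyclohexane-1-carboxylic acid, all-cis | CC(C)[C@H]1CC[C@@H](C[Se]c2ccccc2)[C@@H](C(=O)O)[C@H]1C=C | intermediate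
13 | eastern selenoxide: Se-oxide of 12 | CC(C)[C@H]1CC[C@@H](C[Se](=O)c2ccccc2)[C@@H](C(=O)O)[C@H]1C=C | intermediate (not isolated)
14 | eastern dienoic acid: 2-ethenyl-3-isopropyl-6-methylidenecyclohexane-1-carboxylic acid, all-cis | CC(C)[C@H]1CCC(=C)[C@@H](C(=O)O)[C@H]1C=C | intermediate
15 | tert-butyl 2-(bromomethyl)acrylate | C=C(CBr)C(=O)OC(C)(C)C | starting material
16 | eastern triene ester: 2-(tert-butoxycarbonyl)allyl ester of 14 | CC(C)[C@H]1CCC(=C)[C@@H](C(=O)OCC(=C)C(=O)OC(C)(C)C)[C@H]1C=C | intermediate
17 | eastern seven-membered lactone: tert-butyl 9-methylidene-1-oxo-6-isopropyl-1,3,5a,6,7,8,9,9a-octahydro-2-benzoxepine-4-carboxylate, cis-fused | CC(C)[C@H]1CCC(=C)[C@H]2C(=O)OCC(C(=O)OC(C)(C)C)=C[C@@H]12 | intermediate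
18 | eastern spiro-epoxide: 9-spiro-oxirane of 17, oxygen trans to C-1 | CC(C)[C@H]1CC[C@@]3(CO3)[C@H]2C(=O)OCC(C(=O)OC(C)(C)C)=C[C@@H]12 | intermediate
19 | western cycloadduct diester (mirror image of 6) | CC(C)[C@@H]1C=C[C@H](CO)[C@H](C(=O)OCc2ccccc2)[C@@H]1C(=O)OCc3ccccc3 | intermediate (not isolated)
20 | western lactone benzyl ester (mirror image of 7) | CC(C)[C@@H]1C=C[C@@H]2COC(=O)[C@@H]2[C@@H]1C(=O)OCc3ccccc3 | intermediate
21 | western lactone acid (mirror image of 8) | CC(C)[C@@H]1CC[C@@H]2COC(=O)[C@@H]2[C@@H]1C(=O)O | intermediate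
22 | western thioester (mirror image of 9) | CC(C)[C@@H]1CC[C@@H]2COC(=O)[C@@H]2[C@@H]1C(=O)SCC | intermediate
23 | western aldehyde (mirror image of 10) | CC(C)[C@@H]1CC[C@@H]2COC(=O)[C@@H]2[C@@H]1C=O | intermediate
24 | western vinyl lactone (mirror image of 11) | CC(C)[C@@H]1CC[C@@H]2COC(=O)[C@@H]2[C@@H]1C=C | intermediate
25 | western seleno acid (mirror image of 12) | CC(C)[C@@H]1CC[C@H](C[Se]c2ccccc2)[C@H](C(=O)O)[C@@H]1C=C | intermediate
26 | western selenoxide (mirror image of 13) | CC(C)[C@@H]1CC[C@H](C[Se](=O)c2ccccc2)[C@H](C(=O)O)[C@@H]1C=C | intermediate (not isolated)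
27 | western dienoic acid (mirror image of 14) | CC(C)[C@@H]1CCC(=C)[C@H](C(=O)O)[C@@H]1C=C | intermediate
28 | western triene ester (mirror image of 16) | CC(C)[C@@H]1CCC(=C)[C@H](C(=O)OCC(=C)C(=O)OC(C)(C)C)[C@@H]1C=C | intermediate
29 | western seven-membered lactone (mirror image of 17) | CC(C)[C@@H]1CCC(=C)[C@@H]2C(=O)OCC(C(=O)OC(C)(C)C)=C[C@H]12 | intermediate
30 | western hydroxy acid: 3-isopropyl-6-methylidene-2-[(E)-3-tert-butoxy-2-(hydroxymethyl)-3-oxoprop-1-enyl]cyclohexane-1-carboxylic acid, all-cis | CC(C)[C@@H]1CCC(=C)[C@H](C(=O)O)[C@@H]1/C=C(\CO)C(=O)OC(C)(C)C | intermediate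
31 | western iodo-β-lactone: cis-fused β-lactone of 30 with CH2I on the oxygen-bearing ring carbon | CC(C)[C@@H]1CC[C@]2(CI)OC(=O)[C@@H]2[C@@H]1/C=C(\CO)C(=O)OC(C)(C)C | intermediate
32 | western allylic iodide: tert-butyl (E)-2-(hydroxymethyl)-3-[3-(iodomethyl)-6-isopropylcyclohex-2-en-1-yl]acrylate, 1,6-cis | CC(C)[C@@H]1CCC(CI)=C[C@@H]1/C=C(\CO)C(=O)OC(C)(C)C | intermediate (not isolated)
33 | western allylic acetate: acetoxymethyl analogue of 32 | CC(C)[C@@H]1CCC(COC(C)=O)=C[C@@H]1/C=C(\CO)C(=O)OC(C)(C)C | intermediate
34 | western acetoxy acid: free acrylic acid of 33 | CC(C)[C@@H]1CCC(COC(C)=O)=C[C@@H]1/C=C(\CO)C(=O)O | intermediate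
35 | western acid: (E)-2-(hydroxymethyl)-3-[3-(hydroxymethyl)-6-isopropylcyclohex-2-en-1-yl]acrylic acid, 1,6-cis | CC(C)[C@@H]1CCC(CO)=C[C@@H]1/C=C(\CO)C(=O)O | intermediate
36 | tert-butyl ester of the target | CC(C)[C@H]1CC[C@@](O)(COC(=O)/C(=C/[C@H]2C=C(CO)CC[C@H]2C(C)C)CO)[C@H]2C(=O)OCC(C(=O)OC(C)(C)C)=C[C@@H]12 | intermediate
37 | CNP0361406.12 | CC(C)[C@H]1CC[C@@](O)(COC(=O)/C(=C/[C@H]2C=C(CO)CC[C@H]2C(C)C)CO)[C@H]2C(=O)OCC(C(=O)O)=C[C@@H]12 | target

**Step count and risks**

Total step count: 28. Longest linear sequence: 18 steps (1, 2, 13 to 26, 27, 28).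

Steps most likely to fail:

Step 3 (the new step; step 13 is its mirror-image run and shares the fallback). The maleate may react sluggishly or with low enantioselectivity in the template. A minor enantiomer in either half would end up in a diastereomer of 36 that chromatography removes, so moderate selectivity is tolerable. Fallback with known chemistry, setting out from 4 and coming back at 8 and 21: dienol 4 and maleic anhydride in toluene at 110 °C undergo the classical endo Diels–Alder reaction to the racemic cycloadduct anhydride F1, whose hydroxymethyl group lactonizes at once to the racemic lactone acid F2. Preparative chromatography on a chiral stationary phase separates the eastern unsaturated lactone acid F3 from the western unsaturated lactone acid F4. Hydrogenation (H2, Pd/C) turns F3 into 8 and F4 into 21, so the racemate supplies both halves.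

Step 11. Ring-closing metathesis to a trisubstituted, ester-bearing alkene in a seven-membered lactone may stall. Fallback, setting out from 12 and coming back at 17: ozonolysis of 12 (O3, CH2Cl2/MeOH, −78 °C, then Me2S) cleaves the vinyl group and oxidizes selenium to give the eastern selenoxide aldehyde F5, which on warming eliminates to the eastern aldehyde acid F6. Wittig reaction with tert-butyl 2-bromo-2-(triphenylphosphoranylidene)acetate gives the eastern (Z)-bromoacrylate acid F7. Stille coupling with Bu3SnCH2OH and Pd(PPh3)4 gives, with retention of geometry, the eastern hydroxy acid F8. Mitsunobu lactonization (PPh3, DIAD, high dilution) closes the ring to 17.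

Step 27. The hindered spiro-epoxide may open too slowly with the polyfunctional acid. Fallback, setting out from 17 and 35 and coming back at 36: 17 is dihydroxylated from the open lower face (OsO4 cat., NMO) to the eastern diol lactone F9, which is used at once. Acid 35 is silylated (TBSCl, imidazole) to the western tris-silyl derivative F10, whose silyl ester is hydrolysed on work-up to the western bis-silyl ether acid F11. Yamaguchi esterification (2,4,6-trichlorobenzoyl chloride, Et3N, DMAP) acylates the primary hydroxyl of F9 to the bis-silyl ether of 36, F12. HF·pyridine removes the silyl groups to give 36.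

**Further compounds**

F1 | step 3 | racemic cycloadduct anhydride (both enantiomers) | CC(C)[C@H]1C=C[C@@H](CO)[C@H]2C(=O)OC(=O)[C@@H]12.CC(C)[C@@H]1C=C[C@H](CO)[C@@H]2C(=O)OC(=O)[C@H]12
F2 | step 3 | racemic unsaturated lactone acid (both enantiomers) | CC(C)[C@H]1C=C[C@H]2COC(=O)[C@H]2[C@H]1C(=O)O.CC(C)[C@@H]1C=C[C@@H]2COC(=O)[C@@H]2[C@@H]1C(=O)O
F3 | step 3 | eastern unsaturated lactone acid | CC(C)[C@H]1C=C[C@H]2COC(=O)[C@H]2[C@H]1C(=O)O
F4 | step 3 | western unsaturated lactone acid | CC(C)[C@@H]1C=C[C@@H]2COC(=O)[C@@H]2[C@@H]1C(=O)O
F5 | step 11 | eastern selenoxide aldehyde | CC(C)[C@H]1CC[C@@H](C[Se](=O)c2ccccc2)[C@@H](C(=O)O)[C@H]1C=O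
F6 | step 11 | eastern aldehyde acid | CC(C)[C@H]1CCC(=C)[C@@H](C(=O)O)[C@H]1C=O
F7 | step 11 | eastern (Z)-bromoacrylate acid | CC(C)[C@H]1CCC(=C)[C@@H](C(=O)O)[C@H]1/C=C(\Br)C(=O)OC(C)(C)C
F8 | step 11 | eastern hydroxy acid | CC(C)[C@H]1CCC(=C)[C@@H](C(=O)O)[C@H]1/C=C(\CO)C(=O)OC(C)(C)C
F9 | step 27 | eastern diol lactone | CC(C)[C@H]1CC[C@@](O)(CO)[C@H]2C(=O)OCC(C(=O)OC(C)(C)C)=C[C@@H]12
F10 | step 27 | western tris-silyl derivative | CC(C)[C@@H]1CCC(CO[Si](C)(C)C(C)(C)C)=C[C@@H]1/C=C(\CO[Si](C)(C)C(C)(C)C)C(=O)O[Si](C)(C)C(C)(C)C
F11 | step 27 | western bis-silyl ether acid | CC(C)[C@@H]1CCC(CO[Si](C)(C)C(C)(C)C)=C[C@@H]1/C=C(\CO[Si](C)(C)C(C)(C)C)C(=O)O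
F12 | step 27 | bis-silyl ether of 36 | CC(C)[C@H]1CC[C@@](O)(COC(=O)/C(=C/[C@H]2C=C(CO[Si](C)(C)C(C)(C)C)CC[C@H]2C(C)C)CO[Si](C)(C)C(C)(C)C)[C@H]2C(=O)OCC(C(=O)OC(C)(C)C)=C[C@@H]12
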